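Remarks on the chemistry, made once:
- Kaurane/podocarpane atom numbers are used for all tri- and tetracyclic compounds, and α/β have the sense of the target name (C20 methyl α, H5 β). "Jungermannane" means the target's carbon skeleton (C11–C15 and C13–C16 bonds).
- Assumption: the photoadduct 18 and compounds 19–24 are written as the isomer with the dioxolane oxygens exo (towards C12) and, for 18, the cyclopropane closed onto C14. Isomeric adducts (endo dioxolane, closure onto C9) have the same C11–C15 and C13–C16 bonds and should merge with the main line in step 10 or step 15.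
- Compounds 1, 3 and 15 are taken as purchased.

## The problem

The target is a trans-fused A/B decalin (C20 methyl α, H5 β) with an equatorial acetate at C1 and an axial acetate at C6. It is joined through a tetrasubstituted C8=C9 double bond to a bicyclo[3.2.1]octane: C11 and C13 are bridgeheads, C12 (free hydroxyl) is the one-carbon bridge and C15(=O)–C16(=CH2) the two-carbon bridge. Its seven stereocentres fall into two sets, C1/C5/C6/C10 and C11/C12/C13, separated by the flat C8=C9 unit, so the second set can only be set by long-range control from the first. C11 is at once a bridgehead, allylic and α to the C15 ketone, it sits in a bay next to C1 and its acetate, and the C15–C16 bridge must lie on the β face, opposite the C20 methyl. The C12 carbinol is on a one-atom bridge where inversion by substitution is not possible, so its configuration must come from a reduction, and it must stay free while C1 and C6 are acetylated. The exocyclic enone tolerates neither strong base, nucleophiles nor hydride, and the acetates exclude basic hydrolysis late in the route. The enabling feature is ring C (C8, C9, C11, C12, C13, C14), which has the exact pattern of a dearomatised anisole: oxygen on C12, both ortho carbons C11 and C13 bonded to the two ends of one two-carbon unit (C15–C16), C14 a methylene and C8=C9 the only ring double bond. That is the bicyclo[3.2.1]oct-2-en-8-one obtained when an alkene adds across the 2,6-positions of an anisole in the meta photocycloaddition and the methoxycyclopropane is opened by acid, so rings A, B and C can be made as a flat 12-methoxypodocarpatriene whose C20 methyl shields the α face at C9/C11.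

## Retrosynthesis

**Enone and C12 carbinol (26 back to 19).** The exocyclic enone is made last. Target 26 comes from silyl ether 25, whose C16=C17 bond comes from dehydration of the tertiary α-ketol 23 (C15=O, C16(OH)CH3). C13 is a bridgehead and C15 a carbonyl, so water can only be lost towards the methyl group. Ketol 23 comes from diol 22, this from acetonide 21/20, and the C12 carbinol of 20 from ketone 19. The neighbouring cut, a C15 methylene oxidised late, would need an allylic oxidation next to the electron-rich C8=C9 olefin. The forward steps must deliver hydride to C12 from the C8=C9 side and keep O12 protected through one oxidation and one dehydration.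

**Key disconnection (19 to 14 + 17).** Ketone 19 is cut at C11–C15 and C13–C16, with C14–H and the C12 carbonyl traced back to an aryl methyl ether. This returns the tricyclic anisole 14 and 2,2,4-trimethyl-1,3-dioxole 17. Cutting only C11–C15 or only C13–C16 would leave a bridged or heavily functionalised cyclohexanone as precursor; cutting both restores an aromatic ring. Arene 14 has four stereocentres and no bridged ring. Dioxole 17 supplies C15, C16 and C17 with oxygen on both future sp2 carbons. The forward reaction must give meta addition at C11/C13, on the β face, with the methyl-bearing carbon on C13, and then open the cyclopropane with the proton going to C14.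

**Ring B (14 back to 10).** Diacetate 14 comes from alcohol 13 and ketone 12. Ketone 12 is cut at C9–C10 (and C5–H) to the monocyclic enol ether acetate 10, in which the enol ether is a latent C6 ketone and the trigger for ring closure. The other ring-B bond, C7–C8, would be electronically easier to close (para to methoxy), but would require the aryl group on the quaternary C10 first. With the C9–C10 cut, the C1 acetate stereocentre sits next to the forming quaternary centre and can control it; C5 and C6 then follow from C10.

**Ring A piece (10 back to 5 + 2).** Acetate 10 comes from alcohol 9 and enone 8. Enone 8 is cut at C5–C6 into vinylogous ester 5 and the lithiated enol ether of 2. A catalytic enantioselective reduction of 8, which has a single ketone, sets C1. Ester 5 comes from commercial 3 by two methylations, and 2 from aldehyde 1.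

**Alkene partner (17 back to 15).** Dioxole 17 comes from the commercial chloride 15 by elimination and double-bond migration.

## Roads not taken

**Alternative 1:** the most obvious cut is the retro-1,3-acyl shift, C11–C15 to C8–C15, leading to ent-kaura-9(11),16-dien-15-one A1. The forward key step is photochemical 1,3-acyl migration of the β,γ-unsaturated ketone. This first requires the kaurane bicyclo[3.2.1]octane with a quaternary C8 bridgehead, then rearranges it; the shift is reversible and competes with other enone photochemistry while the exocyclic enone is already present. The chosen plan builds the rearranged bicycle directly from an arene and never makes a quaternary C8.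

**Alternative 2:** Birch reduction of the same anisole ring and stepwise α,α′-annulation of the resulting cyclohexenone. After C11 propargylation, the silyl enol ether A2 would be closed by a gold-catalysed Conia-ene-type cyclisation (Ph3PAuNTf2, monovalent gold). This needs two regioselective enolisations on either side of C12 in the presence of the acetates and four to five operations for what one irradiation does. It also delivers C15 as CH2, so a late allylic oxidation must distinguish the exocyclic olefin from the tetrasubstituted C8=C9 olefin.

**Alternative 3:** oxidative dearomatisation of phenol A3 to a phenoxonium ion and cationic [5+2] cycloaddition with an alkene across C11/C13. This reaction type relies on a para alkoxy group to end the cascade as an enone. Here the para carbon is C8, carbon-substituted, so an allyl cation C9–C8–C14 is left that must take up hydride at C14 from outside and can undergo skeletal shifts. The photochemical route reaches the same bond set without a cation at C8.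

Key step: step 10

## Steps

Step 1
Reactants: 1 4-methoxybenzaldehyde
Product: 2 1-methoxy-4-(2-methoxyethenyl)benzene (E/Z mixture)
Conditions: MeOCH2PPh3Cl, KOtBu, THF, 0 °C to rt
Reagents that add atoms: (methoxymethyl)triphenylphosphonium chloride, COC[P+](c1ccccc1)(c1ccccc1)c1ccccc1.[Cl-]
Why: Wittig olefination of an aromatic aldehyde with the methoxymethylene ylide is routine; both enol ether isomers can be used because the double-bond geometry is lost in step 6.

Step 2
Reactants: 3 3-ethoxy-2-methylcyclohex-2-en-1-one
Product: 5 3-ethoxy-2,6,6-trimethylcyclohex-2-en-1-one, via monomethylated enone 4 (not isolated)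
Conditions: LiN(iPr)2, THF, −78 °C, then MeI; second portion of LiN(iPr)2, then MeI, −78 to 0 °C, one flask
Reagents that add atoms: iodomethane, CI
Why: Kinetic deprotonation of a vinylogous ester occurs at the α′ carbon, so two successive enolate methylations (Stork–Danheiser alkylation) place the gem-dimethyl group next to the ketone without ambiguity; this carbon becomes C4 of the target.

Step 3
Reactants: 5 3-ethoxy-2,6,6-trimethylcyclohex-2-en-1-one; 2 1-methoxy-4-(2-methoxyethenyl)benzene
Product: 8 3-[1-methoxy-2-(4-methoxyphenyl)ethenyl]-2,4,4-trimethylcyclohex-2-en-1-one, via vinyllithium 6 (not isolated), via tertiary carbinol 7 (not isolated)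
Conditions: t-BuLi, THF, −78 to −20 °C (lithiation of 2); then 5, −78 °C; then 0.5 M HCl, THF, 0 °C, short contact
Reagents that add atoms: water, O
Why: Oxygen-directed α-lithiation of the enol ether gives an acyl-anion equivalent small enough to add to the hindered ketone of 5; dilute acid then effects the Stork–Danheiser transposition (loss of water and ethanol), while the β-aryl enol ether, which is protonated much more slowly than the doubly activated carbinol, is kept as a latent C6 ketone.

Step 4
Reactants: 8 3-[1-methoxy-2-(4-methoxyphenyl)ethenyl]-2,4,4-trimethylcyclohex-2-en-1-one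
Product: 9 (1S)-3-[1-methoxy-2-(4-methoxyphenyl)ethenyl]-2,4,4-trimethylcyclohex-2-en-1-ol
Conditions: (R)-Me-CBS oxazaborolidine [(R)-1-methyl-3,3-diphenyltetrahydropyrrolo[1,2-c][1,3,2]oxazaborole] (20 mol %), catecholborane, toluene, −78 °C
Reagents that add atoms: none
Why: Corey–Bakshi–Shibata reduction of a 2-substituted cyclohexenone, the only ketone present; with the α-methylated alkenyl arm as the large group, the (R)-catalyst should give the (1S)-carbinol, the stereocentre (C1 of the target) from which all others are derived.

Step 5
Reactants: 9 (1S)-3-[1-methoxy-2-(4-methoxyphenyl)ethenyl]-2,4,4-trimethylcyclohex-2-en-1-ol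
Product: 10 (1S)-3-[1-methoxy-2-(4-methoxyphenyl)ethenyl]-2,4,4-trimethylcyclohex-2-en-1-yl acetate
Conditions: Ac2O, pyridine, 4-(dimethylamino)pyridine (cat.), CH2Cl2, rt
Reagents that add atoms: acetic anhydride, CC(=O)OC(C)=O
Why: Standard acylation; the acetate is the group the target carries at C1, it prevents redox isomerisation or ionisation of the allylic alcohol in the acid step, and it can shield one face of C10 by participation.

Step 6
Reactants: 10 (1S)-3-[1-methoxy-2-(4-methoxyphenyl)ethenyl]-2,4,4-trimethylcyclohex-2-en-1-yl acetate
Product: 12 (1S,5R,10R)-1α-acetoxy-12-methoxypodocarpa-8,11,13-trien-6-one, via tricyclic enol ether 11 (not isolated)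
Conditions: CF3SO3H (20 mol %), CH2Cl2/(CF3)2CHOH, −40 to 0 °C; then 1 M HCl, THF, rt
Reagents that add atoms: water, O
Why: Protonation of the enol ether at C7 gives an alkoxyallyl cation whose tertiary terminus C10 is attacked by the ortho carbon of the arene (intramolecular Friedel–Crafts cyclialkylation closing ring B); the pseudoaxial C1 acetate, which can also bridge to C10, forces the arene to the opposite face and so sets C10, and hydrolysis of enol ether 11 protonates C5 from the β face, away from the axial C20 and C4 methyls, giving the trans ring fusion, which is also the thermodynamic one.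

Step 7
Reactants: 12 (1S,5R,10R)-1α-acetoxy-12-methoxypodocarpa-8,11,13-trien-6-one
Product: 13 (1S,5R,6S,10R)-1α-acetoxy-12-methoxypodocarpa-8,11,13-trien-6α-ol
Conditions: NaBH4, MeOH/CH2Cl2, 0 °C
Reagents that add atoms: none
Why: Hydride should attack the C6 ketone from the β face because the α face is closed by the syn-axial C20 and C4α methyl groups, giving the axial 6α-alcohol as in 6-oxo steroids; the acetate is not reduced under these conditions.

Step 8
Reactants: 13 (1S,5R,6S,10R)-1α-acetoxy-12-methoxypodocarpa-8,11,13-trien-6α-ol
Product: 14 (1S,5R,6S,10R)-1α,6α-diacetoxy-12-methoxypodocarpa-8,11,13-triene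
Conditions: Ac2O, 4-(dimethylamino)pyridine, Et3N, CH2Cl2, 40 °C
Reagents that add atoms: acetic anhydride, CC(=O)OC(C)=O
Why: Nucleophile-catalysed acylation under forcing conditions for the hindered axial alcohol; both acetates of the target are now in place, so no base-labile group has to be introduced after the enone exists.

Step 9
Reactants: 15 4-(chloromethyl)-2,2-dimethyl-1,3-dioxolane
Product: 17 2,2,4-trimethyl-1,3-dioxole, via exocyclic enol ether 16 (not isolated)
Conditions: KOtBu (2.2 equiv), DMSO, rt to 70 °C; product distilled from the mixture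
Reagents that add atoms: none
Why: E2 dehydrochlorination gives the 4-methylene dioxolane, and the same base in DMSO should move the double bond into the ring by the allyl-ether-to-enol-ether isomerisation (deprotonation at the oxygen-bearing allylic CH2, reprotonation at the terminal carbon), the endocyclic trisubstituted olefin being the more stable isomer.

Step 10
Reactants: 14 (1S,5R,6S,10R)-1α,6α-diacetoxy-12-methoxypodocarpa-8,11,13-triene; 17 2,2,4-trimethyl-1,3-dioxole
Product: 19 15,16-(isopropylidenedioxy)-12-oxojungermann-8-ene-1α,6α-diyl diacetate (C17 as methyl on C16; dioxolane oxygens exo), via meta photocycloadduct 18 (not isolated)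
Conditions: hν (254 nm, low-pressure Hg lamp, quartz), 17 (10 equiv), cyclohexane, Ar, rt, to partial conversion; evaporation; then TsOH·H2O (5 mol %), acetone/H2O 20:1, 0 °C to rt
Reagents that add atoms: water, O
Why: The singlet-excited anisole ring of 14 forms an exciplex with the electron-rich alkene and adds it across the two carbons ortho to the methoxy group (C11 and C13), giving the C11–C15 and C13–C16 bonds and a bicyclo[3.2.1]octenyl biradical (C12 radical, C9–C8–C14 allyl radical) that collapses to the methoxy-vinylcyclopropane 18; the closest known reaction is the meta photocycloaddition of anisole to enol ethers and 1,3-dioxoles, in which the methoxy group directs 2,6-addition. This closes the five-membered ring C11–C15–C16–C13–C12 in a formal [3+2] mode and, transiently, the three-membered ring C12–C13–C14. Acid then protonates C14 and breaks the C12–C14 bond with push from the methoxy oxygen, and the oxocarbenium ion is hydrolysed to the C12 ketone, as known for 1-methoxy meta adducts, which give bicyclo[3.2.1]oct-2-en-8-ones. C11 and C13 are set by the face of the flat ring C that the alkene uses: the axial C20 methyl on C10 lies directly under C9/C11, so the alkene should add from the β face. The orientation is decided in the bay: the methyl group of 17 lies along the alkene axis and would be driven into C1–H and the C1 acetate if its carbon bonded to C11, so the methyl-bearing carbon becomes C16 on C13 and the CH carbon becomes C15 on C11. The exo or endo position of the dioxolane is of no consequence because C15 and C16 both end as sp2 carbons, and either site of cyclopropane closure (C14 or C9) leads to the same ketone as long as the proton goes to the exposed C14 and not to the fully substituted, buttressed C9. The step needs the meta mode to win over ortho addition, which is the usual outcome for a donor arene with a donor alkene, and the acetonide to survive, which the acetone medium secures.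

Step 11
Reactants: 19 15,16-(isopropylidenedioxy)-12-oxojungermann-8-ene-1α,6α-diyl diacetate
Product: 20 12-hydroxy-15,16-(isopropylidenedioxy)jungermann-8-ene-1α,6α-diyl diacetate (12-OH syn to the C15–C16 bridge)
Conditions: NaBH4, MeOH, −20 °C
Reagents that add atoms: none
Why: The strained bridging ketone is the only ketone present; the exo substituents of the two-carbon bridge lie on the approach path over that bridge, so hydride should come from the side of the C8=C9 bridge (axial attack on ring C) and give the alcohol syn to C15–C16, the configuration of the target.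

Step 12
Reactants: 20 12-hydroxy-15,16-(isopropylidenedioxy)jungermann-8-ene-1α,6α-diyl diacetate
Product: 21 12-(tert-butyldimethylsilyloxy)-15,16-(isopropylidenedioxy)jungermann-8-ene-1α,6α-diyl diacetate
Conditions: TBSOTf, 2,6-lutidine, CH2Cl2, 0 °C
Reagents that add atoms: tert-butyldimethylsilyl trifluoromethanesulfonate, CC(C)(C)[Si](C)(C)OS(=O)(=O)C(F)(F)F
Why: Silylation with the triflate reaches the hindered bridge alcohol; the silyl ether keeps O12 distinct from the acetates and is inert to the oxidation and dehydration that follow.

Step 13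
Reactants: 21 12-(tert-butyldimethylsilyloxy)-15,16-(isopropylidenedioxy)jungermann-8-ene-1α,6α-diyl diacetate
Product: 22 12-(tert-butyldimethylsilyloxy)-15,16-dihydroxyjungermann-8-ene-1α,6α-diyl diacetate (cis-diol, C16 tertiary)
Conditions: AcOH/THF/H2O 3:1:1, 45 °C
Reagents that add atoms: none
Why: Mild aqueous acid hydrolyses the acetonide, whose tertiary C16–O bond makes it labile, while a hindered secondary tert-butyldimethylsilyl ether and the acetates should survive.

Step 14
Reactants: 22 12-(tert-butyldimethylsilyloxy)-15,16-dihydroxyjungermann-8-ene-1α,6α-diyl diacetate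
Product: 23 12-(tert-butyldimethylsilyloxy)-16-hydroxy-15-oxojungermann-8-ene-1α,6α-diyl diacetate
Conditions: 2-iodoxybenzoic acid (IBX), DMSO, rt
Reagents that add atoms: none
Why: IBX oxidises the secondary alcohol of a 1,2-diol to the α-ketol without C–C cleavage; only C15 carries an oxidisable carbinol, so no regiochemical question arises.

Step 15
Reactants: 23 12-(tert-butyldimethylsilyloxy)-16-hydroxy-15-oxojungermann-8-ene-1α,6α-diyl diacetate
Product: 25 12-(tert-butyldimethylsilyloxy)-15-oxojungermanna-8,16-diene-1α,6α-diyl diacetate, via chlorosulfite 24 (not isolated)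
Conditions: SOCl2, pyridine, CH2Cl2, −30 to 0 °C
Reagents that add atoms: none
Why: Dehydration of a tertiary α-ketol through its chlorosulfite (E2 with pyridine), as used for tertiary α-hydroxy ketones in steroid chemistry; C13 is a bridgehead and C15 a carbonyl, so only the methyl hydrogens can be lost and the exocyclic enone is the sole possible olefin.

Step 16
Reactants: 25 12-(tert-butyldimethylsilyloxy)-15-oxojungermanna-8,16-diene-1α,6α-diyl diacetate
Product: 26 1α,6α-diacetoxyjungermannenone C
Conditions: HF·pyridine, pyridine/THF, 0 °C to rt
Reagents that add atoms: none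
Why: Buffered fluoride desilylation is non-basic and non-nucleophilic enough to leave the exocyclic enone and both acetates untouched, and it frees only the C12 hydroxyl.

## Compound list

1 | 4-methoxybenzaldehyde | COc1ccc(C=O)cc1 | starting material
2 | 1-methoxy-4-(2-methoxyethenyl)benzene (E/Z mixture) | COC=Cc1ccc(OC)cc1 | intermediate
3 | 3-ethoxy-2-methylcyclohex-2-en-1-one | CCOC1=C(C)C(=O)CCC1 | starting material
4 | 3-ethoxy-2,6-dimethylcyclohex-2-en-1-one (racemic, not isolated) | CCOC1=C(C)C(=O)C(C)CC1 | intermediate
5 | 3-ethoxy-2,6,6-trimethylcyclohex-2-en-1-one | CCOC1=C(C)C(=O)C(C)(C)CC1 | intermediate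
6 | [1-methoxy-2-(4-methoxyphenyl)ethenyl]lithium (not isolated) | [Li]C(OC)=Cc1ccc(OC)cc1 | intermediate
7 | 3-ethoxy-1-[1-methoxy-2-(4-methoxyphenyl)ethenyl]-2,6,6-trimethylcyclohex-2-en-1-ol (racemic, as its lithium alkoxide, not isolated) | CCOC1=C(C)C(O)(C(OC)=Cc2ccc(OC)cc2)C(C)(C)CC1 | intermediate
8 | 3-[1-methoxy-2-(4-methoxyphenyl)ethenyl]-2,4,4-trimethylcyclohex-2-en-1-one | COC(=Cc1ccc(OC)cc1)C1=C(C)C(=O)CCC1(C)C | intermediate
9 | (1S)-3-[1-methoxy-2-(4-methoxyphenyl)ethenyl]-2,4,4-trimethylcyclohex-2-en-1-ol | CC1(C)CC[C@H](O)C(C)=C1C(OC)=Cc1ccc(OC)cc1 | intermediate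
10 | (1S)-3-[1-methoxy-2-(4-methoxyphenyl)ethenyl]-2,4,4-trimethylcyclohex-2-en-1-yl acetate | CC1(C)CC[C@H](OC(C)=O)C(C)=C1C(OC)=Cc1ccc(OC)cc1 | intermediate
11 | 1α-acetoxy-6,12-dimethoxy-10α-methylpodocarpa-5,8,11,13-tetraene (not isolated) | COc1cc3c(cc1)CC(OC)=C4C(C)(C)CC[C@H](OC(C)=O)[C@@]34C | intermediate
12 | (1S,5R,10R)-1α-acetoxy-12-methoxypodocarpa-8,11,13-trien-6-one (5β-H, 10α-CH3) | COc1cc3c(cc1)CC(=O)[C@@H]4C(C)(C)CC[C@H](OC(C)=O)[C@@]34C | intermediate
13 | (1S,5R,6S,10R)-1α-acetoxy-12-methoxypodocarpa-8,11,13-trien-6α-ol | COc1cc3c(cc1)C[C@H](O)[C@@H]4C(C)(C)CC[C@H](OC(C)=O)[C@@]34C | intermediate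
14 | (1S,5R,6S,10R)-1α,6α-diacetoxy-12-methoxypodocarpa-8,11,13-triene | COc1cc3c(cc1)C[C@H](OC(C)=O)[C@@H]4C(C)(C)CC[C@H](OC(C)=O)[C@@]34C | intermediate
15 | 4-(chloromethyl)-2,2-dimethyl-1,3-dioxolane (racemic) | ClCC1COC(C)(C)O1 | starting material
16 | 2,2-dimethyl-4-methylene-1,3-dioxolane (not isolated) | C=C1COC(C)(C)O1 | intermediate
17 | 2,2,4-trimethyl-1,3-dioxole | CC1=COC(C)(C)O1 | intermediate
18 | meta photocycloadduct: 12,14-cyclo-15,16-(isopropylidenedioxy)-12-methoxyjungermann-8-ene-1α,6α-diyl diacetate (C15 on C11, C16 with methyl on C13, dioxolane oxygens exo; not isolated) | C[C@@]15OC(C)(C)O[C@H]5[C@@H]2C3=C(C[C@H](OC(C)=O)[C@@H]4C(C)(C)CC[C@H](OC(C)=O)[C@@]34C)[C@@H]6[C@H]1[C@]26OC | intermediate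
19 | 15,16-(isopropylidenedioxy)-12-oxojungermann-8-ene-1α,6α-diyl diacetate | C[C@@]15OC(C)(C)O[C@H]5[C@@H]2C3=C(C[C@H](OC(C)=O)[C@@H]4C(C)(C)CC[C@H](OC(C)=O)[C@@]34C)C[C@H]1C2=O | intermediate
20 | 12-hydroxy-15,16-(isopropylidenedioxy)jungermann-8-ene-1α,6α-diyl diacetate (12-OH syn to the C15–C16 bridge) | C[C@@]15OC(C)(C)O[C@H]5[C@@H]2C3=C(C[C@H](OC(C)=O)[C@@H]4C(C)(C)CC[C@H](OC(C)=O)[C@@]34C)C[C@H]1[C@@H]2O | intermediate
21 | 12-(tert-butyldimethylsilyloxy)-15,16-(isopropylidenedioxy)jungermann-8-ene-1α,6α-diyl diacetate | C[C@@]15OC(C)(C)O[C@H]5[C@@H]2C3=C(C[C@H](OC(C)=O)[C@@H]4C(C)(C)CC[C@H](OC(C)=O)[C@@]34C)C[C@H]1[C@@H]2O[Si](C)(C)C(C)(C)C | intermediate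
22 | 12-(tert-butyldimethylsilyloxy)-15,16-dihydroxyjungermann-8-ene-1α,6α-diyl diacetate (cis-diol, both hydroxyls exo) | C[C@]1(O)[C@@H](O)[C@@H]2C3=C(C[C@H](OC(C)=O)[C@@H]4C(C)(C)CC[C@H](OC(C)=O)[C@@]34C)C[C@H]1[C@@H]2O[Si](C)(C)C(C)(C)C | intermediate
23 | 12-(tert-butyldimethylsilyloxy)-16-hydroxy-15-oxojungermann-8-ene-1α,6α-diyl diacetate | C[C@]1(O)C(=O)[C@@H]2C3=C(C[C@H](OC(C)=O)[C@@H]4C(C)(C)CC[C@H](OC(C)=O)[C@@]34C)C[C@H]1[C@@H]2O[Si](C)(C)C(C)(C)C | intermediate
24 | 16-O-chlorosulfinyl derivative of 23 (not isolated) | C[C@]1(OS(Cl)=O)C(=O)[C@@H]2C3=C(C[C@H](OC(C)=O)[C@@H]4C(C)(C)CC[C@H](OC(C)=O)[C@@]34C)C[C@H]1[C@@H]2O[Si](C)(C)C(C)(C)C | intermediate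
25 | 12-(tert-butyldimethylsilyloxy)-15-oxojungermanna-8,16-diene-1α,6α-diyl diacetate | C=C1C(=O)[C@@H]2C3=C(C[C@H](OC(C)=O)[C@@H]4C(C)(C)CC[C@H](OC(C)=O)[C@@]34C)C[C@H]1[C@@H]2O[Si](C)(C)C(C)(C)C | intermediate
26 | 1α,6α-diacetoxyjungermannenone C | C=C1C(=O)[C@@H]2C3=C(C[C@H](OC(C)=O)[C@@H]4C(C)(C)CC[C@H](OC(C)=O)[C@@]34C)C[C@H]1[C@@H]2O | target

## Step count and least certain steps

Total: 16 steps. Longest linear sequence: 14 steps (steps 2–8 and 10–16, from 3).

**Step 10 (key step).** The exciplex may collapse by ortho ([2+2]) addition instead of the meta mode, the alkene may add with poor face or orientation selectivity, or the fragmentation may deliver the proton to C9 and leave the olefin at C8=C14. The fallback builds the bicycle in the ground state and sets out from 13. K2CO3 in MeOH removes the acetate and gives 1α,6α-dihydroxy-12-methoxypodocarpa-8,11,13-triene F1. Birch reduction (Li, NH3/THF, t-BuOH) gives 12-methoxypodocarpa-8,12-diene-1α,6α-diol F2, which oxalic acid hydrolyses to 1α,6α-dihydroxypodocarp-8-en-12-one F3; Ac2O with 4-(dimethylamino)pyridine gives its diacetate F4. KN(SiMe3)2 and 2,3-dibromopropene alkylate the doubly activated C11 from the β face to the 11β-(2-bromoallyl) ketone F5. Intramolecular α-alkenylation of the ketone at C13 (Pd2(dba)3 as source of zerovalent palladium, a biaryl phosphine, KOPh) closes the bicycle to 12-oxojungermanna-8,16-diene-1α,6α-diyl diacetate F6. NaBH4 gives the 12-alcohol F7 (the C12 epimers are separated and the undesired one reoxidised), SeO2/t-BuOOH hydroxylates C15 to the 12,15-diol F8, and MnO2 oxidises only the allylic C15 carbinol, which comes back to the route at 26.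

**Step 3.** t-BuLi may add to the styrene unit and eliminate methoxide, or metalate the anisole ring, instead of removing the vinylic α-proton; the enol ether may also be hydrolysed during the transposition. The fallback sets out from 5: (E)-2-(4-methoxyphenyl)ethenyllithium (from the bromide and t-BuLi) adds and, after acid, gives 3-[(E)-2-(4-methoxyphenyl)ethenyl]-2,4,4-trimethylcyclohex-2-en-1-one F9. mCPBA epoxidises the distal styrenyl bond to the epoxide F10. BF3·OEt2 rearranges this (Meinwald rearrangement, hydride shift to the benzylic cation) to the ene-dione 3-[(4-methoxyphenyl)acetyl]-2,4,4-trimethylcyclohex-2-en-1-one F11. KN(SiMe3)2 removes the most acidic, benzylic C7 proton and CF3SO3Me O-methylates the enolate, which comes back to the route at 8.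

**Step 6.** The arene may attack through its methoxy-activated ipso carbon (spirocyclisation followed by non-selective 1,2-shift), or the C1 acetate may control the face of C10 incompletely. The fallback replaces the cationic closure by a pericyclic one and sets out from 10. Irradiation at 300 nm in degassed cyclohexane with n-PrNH2 isomerises the enol ether double bond and closes the aryl-diene by 6π-electrocyclisation to the dearomatised triene F12. The amine-mediated hydrogen shift from C9 to C7 restores the arene and gives 11, which is hydrolysed as in step 6 and comes back to the route at 12. Here the new bond can only form at the ortho carbon.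

**Step 9.** The base may stop at the exocyclic isomer or establish an unfavourable equilibrium. The fallback sets out from 15: KOH at high temperature gives 16, which is isolated by distillation and isomerised by metal-hydride addition–elimination with RuHCl(CO)(PPh3)3, coming back to the route at 17.

**Step 15.** The hindered tertiary chlorosulfite may eliminate slowly, allowing α-ketol rearrangement (methyl shift) or addition of chloride to the enone formed. The fallback sets out from 23: SmI2 in THF/MeOH cleaves the α-hydroxyl to the α-methyl ketone F13, TMSOTf/Et3N gives the silyl enol ether F14, which can only form towards C16, and Pd(OAc)2 in MeCN (Saegusa oxidation) removes a methyl hydrogen, coming back to the route at 25.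

## Further compounds

F1 | step 10 | 1α,6α-dihydroxy-12-methoxypodocarpa-8,11,13-triene | COc1cc3c(cc1)C[C@H](O)[C@@H]4C(C)(C)CC[C@H](O)[C@@]34C
F2 | step 10 | 12-methoxypodocarpa-8,12-diene-1α,6α-diol | COC1CC3=C(CC=1)C[C@H](O)[C@@H]4C(C)(C)CC[C@H](O)[C@@]34C
F3 | step 10 | 1α,6α-dihydroxypodocarp-8-en-12-one | O=C1CC3=C(CC1)C[C@H](O)[C@@H]4C(C)(C)CC[C@H](O)[C@@]34C
F4 | step 10 | 12-oxopodocarp-8-ene-1α,6α-diyl diacetate | O=C1CC3=C(CC1)C[C@H](OC(C)=O)[C@@H]4C(C)(C)CC[C@H](OC(C)=O)[C@@]34C
F5 | step 10 | 11β-(2-bromoprop-2-enyl)-12-oxopodocarp-8-ene-1α,6α-diyl diacetate | C=C(Br)C[C@@H]2C3=C(C[C@H](OC(C)=O)[C@@H]4C(C)(C)CC[C@H](OC(C)=O)[C@@]34C)CCC2=O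
F6 | step 10 | 12-oxojungermanna-8,16-diene-1α,6α-diyl diacetate | C=C1C[C@@H]2C3=C(C[C@H](OC(C)=O)[C@@H]4C(C)(C)CC[C@H](OC(C)=O)[C@@]34C)C[C@H]1C2=O
F7 | step 10 | 12-hydroxyjungermanna-8,16-diene-1α,6α-diyl diacetate (12-OH syn to the C15–C16 bridge) | C=C1C[C@@H]2C3=C(C[C@H](OC(C)=O)[C@@H]4C(C)(C)CC[C@H](OC(C)=O)[C@@]34C)C[C@H]1[C@@H]2O
F8 | step 10 | 12,15-dihydroxyjungermanna-8,16-diene-1α,6α-diyl diacetate (either C15 epimer) | C=C1C(O)[C@@H]2C3=C(C[C@H](OC(C)=O)[C@@H]4C(C)(C)CC[C@H](OC(C)=O)[C@@]34C)C[C@H]1[C@@H]2O
F9 | step 3 | 3-[(E)-2-(4-methoxyphenyl)ethenyl]-2,4,4-trimethylcyclohex-2-en-1-one | COc1ccc(/C=C/C2=C(C)C(=O)CCC2(C)C)cc1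
F10 | step 3 | 3-[3-(4-methoxyphenyl)oxiran-2-yl]-2,4,4-trimethylcyclohex-2-en-1-one (racemic trans-epoxide) | COc1ccc(C2OC2C2=C(C)C(=O)CCC2(C)C)cc1
F11 | step 3 | 3-[(4-methoxyphenyl)acetyl]-2,4,4-trimethylcyclohex-2-en-1-one | COc1ccc(CC(=O)C2=C(C)C(=O)CCC2(C)C)cc1
F12 | step 6 | 1α-acetoxy-6,12-dimethoxy-10α-methylpodocarpa-5,7,11,13-tetraene (dearomatised cyclisation product, C9 configuration not relevant) | COC1=CC3C(C=C1)=CC(OC)=C4C(C)(C)CC[C@H](OC(C)=O)[C@@]34C
F0 | step 9 | none | none
F13 | step 15 | 12-(tert-butyldimethylsilyloxy)-16-methyl-15-oxo-17-norjungermann-8-ene-1α,6α-diyl diacetate (C17 as methyl, either C16 epimer) | CC1C(=O)[C@@H]2C3=C(C[C@H](OC(C)=O)[C@@H]4C(C)(C)CC[C@H](OC(C)=O)[C@@]34C)C[C@H]1[C@@H]2O[Si](C)(C)C(C)(C)C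
F14 | step 15 | 15-trimethylsilyl enol ether of F13 (C15=C16) | CC1=C(O[Si](C)(C)C)[C@@H]2C3=C(C[C@H](OC(C)=O)[C@@H]4C(C)(C)CC[C@H](OC(C)=O)[C@@]34C)C[C@H]1[C@@H]2O[Si](C)(C)C(C)(C)C
A1 | alternative 1 | 1α,6α-diacetoxy-12-hydroxy-ent-kaura-9(11),16-dien-15-one | C=C1C(=O)[C@@]23C[C@H](OC(C)=O)[C@@H]4C(C)(C)CC[C@H](OC(C)=O)[C@@]4(C)C2=C[C@@H](O)[C@@H]1C3
A2 | alternative 2 | 11β-(prop-2-ynyl)-12-(tert-butyldimethylsilyloxy)podocarpa-8,12-diene-1α,6α-diyl diacetate | C#CC[C@@H]2C3=C(C[C@H](OC(C)=O)[C@@H]4C(C)(C)CC[C@H](OC(C)=O)[C@@]34C)CC=C2O[Si](C)(C)C(C)(C)C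
A3 | alternative 3 | 12-hydroxypodocarpa-8,11,13-triene-1α,6α-diyl diacetate | Oc1cc3c(cc1)C[C@H](OC(C)=O)[C@@H]4C(C)(C)CC[C@H](OC(C)=O)[C@@]34C
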